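Numbering: chroman O1, C2–C4, C4a–C8a (rings C and A); pendant ring B is C1'–C6'; ring D is the 2,2-dimethylpyran fused at C4'–C5'.
Retrosynthetic cuts: ring D at O–C(CH3)2 and C5'–CH (propargyl ether Claisen cascade); ring C at C3–C4, traced back to a C3=C4 olefin (ring-closing metathesis); O1–C2 (allylic etherification); C2'–CH2 of the prenyl group (aromatic Claisen rearrangement).
Enabling feature: within ring C only C3 and C4 are bare methylene carbons. They form the two-carbon bridge from the stereogenic C2 to C4a of ring A, so each can begin as the inner carbon of a vinyl group, one on C2 and one on C4a.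
Forward order: prenylated ring B aldehyde, then cinnamyl carbonate; union with the ring A vinylphenol at O1–C2; closure of ring C; saturation of C3=C4; annulation of ring D on the freed C4' phenol; removal of the two MOM groups.
Stereochemistry: C2 is the only stereocentre. It is set as R by the chiral ligand in the iridium-catalysed branched etherification, and no later step breaks one of its bonds.

Key step: step 12

Abbreviations: MOM = CH2OCH3; SEM = CH2OCH2CH2Si(CH3)3; prenyl = 3-methylbut-2-en-1-yl; ArB = 3-(MOM-oxy)-2-prenyl-4-(SEM-oxy)phenyl; L* = (Ra,Rc,Rc)-O,O'-(1,1'-binaphthalene-2,2'-diyl) N,N-bis[1-(2-methoxyphenyl)ethyl]phosphoramidite.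
Assumption: for aryl-substituted allyl carbonates and oxygen nucleophiles the (Ra,Rc,Rc) ligand series is taken to deliver the (R)-ether. Both ligand antipodes are available, so the sense would be checked on 16 and the antipode used if it proves opposite.

Step 1
Reactants: 1 2,4-dihydroxybenzaldehyde
Product: 2 2-hydroxy-4-(methoxymethoxy)benzaldehyde
Conditions: MOMCl (1.05 equiv), K2CO3, acetone, 0 °C to rt
Reagents that add atoms: chloromethyl methyl ether (MOMCl), COCCl
Why: Williamson-type O-alkylation that is regioselective because the C2 hydroxyl is held in a hydrogen bond to the formyl oxygen, so only the free and more acidic C4 hydroxyl reacts.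

Step 2
Reactants: 2 2-hydroxy-4-(methoxymethoxy)benzaldehyde
Product: 3 5-(methoxymethoxy)-2-vinylphenol
Conditions: CH3PPh3Br (1.5 equiv), KOt-Bu (2.6 equiv), THF, 0 °C to rt; neutral work-up, stored cold over BHT
Reagents that add atoms: methyltriphenylphosphonium bromide, C[P+](c1ccccc1)(c1ccccc1)c1ccccc1.[Br-]
Why: Wittig methylenation, which tolerates the phenol once the extra base has deprotonated it and is the standard way from salicylaldehydes to 2-vinylphenols.

Step 3
Reactants: 4 3,4-dihydroxybenzaldehyde
Product: 5 3-hydroxy-4-(SEM-oxy)benzaldehyde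
Conditions: SEMCl (1.0 equiv), K2CO3 (1.1 equiv), acetone, 0 °C to rt
Reagents that add atoms: 2-(trimethylsilyl)ethoxymethyl chloride (SEMCl), C[Si](C)(C)CCOCCl
Why: Regioselective O-alkylation in which one equivalent of weak base ionises only the C4 hydroxyl acidified by the para formyl group, as is known for chloromethyl ethers and benzyl halides on this aldehyde; a fluoride-labile acetal is preferred to a silyl ether because it cannot migrate to the neighbouring oxygen in the basic steps that follow.

Step 4
Reactants: 5 3-hydroxy-4-(SEM-oxy)benzaldehyde; 6 3-chloro-3-methylbut-1-yne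
Product: 7 3-[(2-methylbut-3-yn-2-yl)oxy]-4-(SEM-oxy)benzaldehyde
Conditions: DBU, CuCl2 (1 mol %), MeCN, 0 °C
Reagents that add atoms: none
Why: Copper-catalysed O-propargylation of a phenol with a tertiary propargylic chloride, which runs through a copper-stabilised propargyl/allenyl cation and therefore works at a tertiary carbon where direct displacement cannot.

Step 5
Reactants: 7 3-[(2-methylbut-3-yn-2-yl)oxy]-4-(SEM-oxy)benzaldehyde
Product: 8 3-[(2-methylbut-3-en-2-yl)oxy]-4-(SEM-oxy)benzaldehyde
Conditions: H2 (1 atm), Pd/CaCO3–Pb(OAc)2 (Lindlar catalyst), quinoline, EtOAc, rt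
Reagents that add atoms: none
Why: Lindlar semihydrogenation stops at the terminal alkene and leaves the aldehyde and both acetals untouched.

Step 6
Reactants: 8 3-[(2-methylbut-3-en-2-yl)oxy]-4-(SEM-oxy)benzaldehyde
Product: 10 3-hydroxy-2-prenyl-4-(SEM-oxy)benzaldehyde, via prenyl cyclohexadienone 9 (not isolated)
Conditions: o-xylene, 130 °C, sealed tube, argon
Reagents that add atoms: none
Why: Aromatic Claisen rearrangement of a 1,1-dimethylallyl aryl ether, a [3,3] shift that inverts the allyl unit into a prenyl group and can end productively only at C2 because the other ortho carbon C4 bears oxygen, after which dienone 9 tautomerises to the phenol.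

Step 7
Reactants: 10 3-hydroxy-2-prenyl-4-(SEM-oxy)benzaldehyde
Product: 11 3-(MOM-oxy)-2-prenyl-4-(SEM-oxy)benzaldehyde (ArB-CHO)
Conditions: MOMCl, i-Pr2NEt, CH2Cl2, 0 °C to 40 °C
Reagents that add atoms: chloromethyl methyl ether (MOMCl), COCCl
Why: Standard MOM protection of a phenol under amine base, in which the small and highly reactive chloromethyl ether still reaches the flanked C3 oxygen and no acid is present that could cyclise the prenyl group onto it.

Step 8
Reactants: 11 ArB-CHO
Product: 12 ethyl (E)-3-ArB-prop-2-enoate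
Conditions: (EtO)2P(O)CH2CO2Et, NaH, THF, 0 °C to rt
Reagents that add atoms: triethyl phosphonoacetate, CCOC(=O)CP(=O)(OCC)OCC
Why: Horner–Wadsworth–Emmons olefination with a stabilised phosphonate gives the E-cinnamate reliably, also from benzaldehydes with one ortho substituent.

Step 9
Reactants: 12 ethyl (E)-3-ArB-prop-2-enoate
Product: 13 (E)-3-ArB-prop-2-en-1-ol
Conditions: i-Bu2AlH (2.4 equiv), CH2Cl2, −78 °C; aq potassium sodium tartrate
Reagents that add atoms: none
Why: 1,2-Reduction of an enoate with i-Bu2AlH gives the allylic alcohol without touching the olefins or the acetals.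

Step 10
Reactants: 13 (E)-3-ArB-prop-2-en-1-ol
Product: 14 (E)-3-ArB-prop-2-en-1-yl methyl carbonate
Conditions: ClCO2Me, pyridine, CH2Cl2, 0 °C
Reagents that add atoms: methyl chloroformate, COC(=O)Cl
Why: Acylation of a primary allylic alcohol to the linear methyl carbonate, the leaving group on which branched-selective iridium catalysis is best established.

Step 11
Reactants: 3 5-(methoxymethoxy)-2-vinylphenol; 14 (E)-3-ArB-prop-2-en-1-yl methyl carbonate
Product: 16 (R)-1-ArB-prop-2-en-1-yl 5-(methoxymethoxy)-2-vinylphenyl ether, via lithium phenoxide 15 (not isolated)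
Conditions: 3 (1.5 equiv), n-BuLi, THF, −78 °C to rt; then 14, [Ir(cod)Cl]2 (2 mol %), L* (4 mol %, pre-activated with n-PrNH2 at 50 °C, volatiles removed), THF, rt; stopped at full conversion
Reagents that add atoms: none
Why: Iridium-catalysed asymmetric allylic etherification, in which ionisation of 14 on the cyclometalated iridium–phosphoramidite complex gives an allyl complex that phenoxide 15 attacks anti to the metal at the aryl-bearing terminus, the ligand fixing the face so that C2 forms as R, and the ligand with 2-methoxyphenyl arms is chosen because it copes best with ortho-substituted cinnamyl carbonates.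

Step 12
Reactants: 16 (R)-1-ArB-prop-2-en-1-yl 5-(methoxymethoxy)-2-vinylphenyl ether
Product: 17 (R)-2-ArB-7-(methoxymethoxy)-2H-chromene
Conditions: RuCl2(PCy3)2(=CHPh) (first-generation Grubbs catalyst, 5 mol %), CH2Cl2 (0.01 M, acid-free), rt, argon purge, dark; used at once
Reagents that add atoms: none
Why: After loss of one PCy3 the catalyst exchanges its benzylidene for one of the two terminal vinyl groups, the new ruthenium alkylidene adds to the other vinyl group by intramolecular [2+2] cycloaddition, and cycloreversion of the ruthenacyclobutane delivers C3=C4 plus a ruthenium methylidene that carries the chain, ethene being the only coproduct. The closest known reaction type is ring-closing olefin metathesis of allyl 2-vinylphenyl ethers to 2H-chromenes, which this catalyst performs well. Ring C closes as a six-membered ring with both CH2 termini expelled, so the new double bond is endocyclic and necessarily cis. No stereocentre is created, and C2 keeps the R configuration of step 11 because none of its four bonds takes part. The selectivity required is terminal vinyl over the trisubstituted prenyl olefin, which with the C2 vinyl group could close a 1,4-dihydronaphthalene with loss of isobutene; an alkylidene loaded on ring A could reach the prenyl group only through a nine-membered ring, and one loaded on C3 chooses at equal ring size between a monosubstituted and a trisubstituted partner, where this bis(phosphine) catalyst strongly prefers the former. Room temperature, darkness and acid-free solvent keep the 2-aryl-2H-chromene from electrocyclic opening to the ortho-quinone methide, the one pathway that would erase C2.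

Step 13
Reactants: 17 (R)-2-ArB-7-(methoxymethoxy)-2H-chromene
Product: 18 (R)-2-ArB-7-(methoxymethoxy)chroman
Conditions: 2-O2NC6H4SO2NHNH2 (excess, in portions), Et3N, CH2Cl2, rt, dark
Reagents that add atoms: none
Why: Diimide reduction, a concerted syn transfer of two hydrogens whose rate drops steeply with olefin substitution, so the cis-disubstituted C3=C4 is saturated while the prenyl olefin remains, and which cannot hydrogenolyse the benzylic C2–O1 bond and runs at a temperature that does not endanger C2.

Step 14
Reactants: 18 (R)-2-ArB-7-(methoxymethoxy)chroman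
Product: 19 4-[(2R)-7-(methoxymethoxy)chroman-2-yl]-2-(methoxymethoxy)-3-prenylphenol
Conditions: Bu4NF (3 equiv), 4 Å MS, THF, 60 °C
Reagents that add atoms: none
Why: Fluoride-induced fragmentation of a phenolic SEM ether (attack at silicon, then loss of ethene and formaldehyde), to which the silicon-free MOM acetals are inert, so only the C4' phenol is released.

Step 15
Reactants: 19 4-[(2R)-7-(methoxymethoxy)chroman-2-yl]-2-(methoxymethoxy)-3-prenylphenol; 6 3-chloro-3-methylbut-1-yne
Product: 20 (2R)-7-(methoxymethoxy)-2-{3-(methoxymethoxy)-4-[(2-methylbut-3-yn-2-yl)oxy]-2-prenylphenyl}chroman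
Conditions: DBU, CuCl2 (1 mol %), MeCN, 0 °C to rt
Reagents that add atoms: none
Why: The same copper-catalysed O-propargylation as in step 4, here on the only free hydroxyl, whose acetal neighbour at C3' cannot migrate under base.

Step 16
Reactants: 20 (2R)-7-(methoxymethoxy)-2-{3-(methoxymethoxy)-4-[(2-methylbut-3-yn-2-yl)oxy]-2-prenylphenyl}chroman
Product: 24 (2R)-7-(methoxymethoxy)-2-[8-(methoxymethoxy)-2,2-dimethyl-7-prenyl-2H-chromen-6-yl]chroman, via allenyl cyclohexadienone 21 (not isolated), via ortho-allenylphenol 22 (not isolated), via ortho-quinone methide 23 (not isolated)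
Conditions: o-xylene, 140 °C, argon
Reagents that add atoms: none
Why: Thermal aryl propargyl ether Claisen cascade, in which the [3,3] shift goes to C5', the only free ortho carbon, giving 21, which enolises to 22, undergoes a [1,5]-hydrogen shift to 23 and closes ring D by oxa-6π electrocyclisation, while the saturated C2 centre is thermally inert.

Step 17
Reactants: 24 (2R)-7-(methoxymethoxy)-2-[8-(methoxymethoxy)-2,2-dimethyl-7-prenyl-2H-chromen-6-yl]chroman
Product: 25 6-[(2R)-7-hydroxychroman-2-yl]-2,2-dimethyl-7-prenyl-2H-chromen-8-ol (target)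
Conditions: HCl (cat), MeOH, rt to 40 °C; NaHCO3 quench as soon as conversion is complete
Reagents that add atoms: none
Why: Acid-catalysed acetal exchange with methanol, the usual release of phenolic MOM ethers in prenylated and chromene-bearing phenols, run dilute and mild so that the prenyl group, ring D and the C2–O1 bond are not protonated productively.

Compound list
1 | 2,4-dihydroxybenzaldehyde | O=Cc1ccc(O)cc1O | starting material
2 | 2-hydroxy-4-(methoxymethoxy)benzaldehyde | O=Cc1ccc(OCOC)cc1O | intermediate
3 | 5-(methoxymethoxy)-2-vinylphenol | C=Cc1ccc(OCOC)cc1O | intermediate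
4 | 3,4-dihydroxybenzaldehyde | O=Cc1ccc(O)c(O)c1 | starting material
5 | 3-hydroxy-4-{[2-(trimethylsilyl)ethoxy]methoxy}benzaldehyde | O=Cc1ccc(OCOCC[Si](C)(C)C)c(O)c1 | intermediate
6 | 3-chloro-3-methylbut-1-yne | C#CC(C)(C)Cl | starting material
7 | 3-[(2-methylbut-3-yn-2-yl)oxy]-4-{[2-(trimethylsilyl)ethoxy]methoxy}benzaldehyde | O=Cc1ccc(OCOCC[Si](C)(C)C)c(OC(C)(C)C#C)c1 | intermediate
8 | 3-[(2-methylbut-3-en-2-yl)oxy]-4-{[2-(trimethylsilyl)ethoxy]methoxy}benzaldehyde | O=Cc1ccc(OCOCC[Si](C)(C)C)c(OC(C)(C)C=C)c1 | intermediate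
9 | 6-(3-methylbut-2-en-1-yl)-5-oxo-4-{[2-(trimethylsilyl)ethoxy]methoxy}cyclohexa-1,3-diene-1-carbaldehyde (racemic, transient) | O=CC1=CC=C(OCOCC[Si](C)(C)C)C(=O)C1CC=C(C)C | intermediate
10 | 3-hydroxy-2-(3-methylbut-2-en-1-yl)-4-{[2-(trimethylsilyl)ethoxy]methoxy}benzaldehyde | CC(C)=CCc1c(C=O)ccc(OCOCC[Si](C)(C)C)c1O | intermediate
11 | 3-(methoxymethoxy)-2-(3-methylbut-2-en-1-yl)-4-{[2-(trimethylsilyl)ethoxy]methoxy}benzaldehyde | CC(C)=CCc1c(C=O)ccc(OCOCC[Si](C)(C)C)c1OCOC | intermediate
12 | ethyl (E)-3-ArB-prop-2-enoate | CC(C)=CCc1c(/C=C/C(=O)OCC)ccc(OCOCC[Si](C)(C)C)c1OCOC | intermediate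
13 | (E)-3-ArB-prop-2-en-1-ol | CC(C)=CCc1c(/C=C/CO)ccc(OCOCC[Si](C)(C)C)c1OCOC | intermediate
14 | (E)-3-ArB-prop-2-en-1-yl methyl carbonate | CC(C)=CCc1c(/C=C/COC(=O)OC)ccc(OCOCC[Si](C)(C)C)c1OCOC | intermediate
15 | lithium 5-(methoxymethoxy)-2-vinylphenoxide | C=Cc1ccc(OCOC)cc1[O-].[Li+] | intermediate
16 | (R)-1-ArB-prop-2-en-1-yl 5-(methoxymethoxy)-2-vinylphenyl ether | CC(C)=CCc1c([C@@H](C=C)Oc2cc(OCOC)ccc2C=C)ccc(OCOCC[Si](C)(C)C)c1OCOC | intermediate
17 | (R)-2-ArB-7-(methoxymethoxy)-2H-chromene | CC(C)=CCc1c([C@H]2C=Cc3ccc(OCOC)cc3O2)ccc(OCOCC[Si](C)(C)C)c1OCOC | intermediate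
18 | (R)-2-ArB-7-(methoxymethoxy)chroman | CC(C)=CCc1c([C@H]2CCc3ccc(OCOC)cc3O2)ccc(OCOCC[Si](C)(C)C)c1OCOC | intermediate
19 | 4-[(2R)-7-(methoxymethoxy)chroman-2-yl]-2-(methoxymethoxy)-3-(3-methylbut-2-en-1-yl)phenol | CC(C)=CCc1c([C@H]2CCc3ccc(OCOC)cc3O2)ccc(O)c1OCOC | intermediate
20 | (2R)-7-(methoxymethoxy)-2-{3-(methoxymethoxy)-4-[(2-methylbut-3-yn-2-yl)oxy]-2-(3-methylbut-2-en-1-yl)phenyl}chroman | CC(C)=CCc1c([C@H]2CCc3ccc(OCOC)cc3O2)ccc(OC(C)(C)C#C)c1OCOC | intermediate
21 | 6-(3-methylbuta-1,2-dienyl)cyclohexa-2,4-dienone from the [3,3] shift (C5' sp3, C4'=O; 2R at the chroman) | CC(C)=CCC1=C(OCOC)C(=O)C(C=C=C(C)C)C=C1[C@H]2CCc3ccc(OCOC)cc3O2 | intermediate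
22 | 4'-hydroxy-5'-(3-methylbuta-1,2-dienyl) flavan (2R) | CC(C)=CCc1c([C@H]2CCc3ccc(OCOC)cc3O2)cc(C=C=C(C)C)c(O)c1OCOC | intermediate
23 | ortho-quinone methide with C4'=O and C5'=CH–CH=C(CH3)2 (2R) | CC(C)=CCC1=C(OCOC)C(=O)C(=CC=C(C)C)C=C1[C@H]2CCc3ccc(OCOC)cc3O2 | intermediate
24 | (2R)-7-(methoxymethoxy)-2-[8-(methoxymethoxy)-2,2-dimethyl-7-(3-methylbut-2-en-1-yl)-2H-chromen-6-yl]chroman | CC(C)=CCc1c([C@H]2CCc3ccc(OCOC)cc3O2)cc2c(c1OCOC)OC(C)(C)C=C2 | intermediate
25 | 6-[(2R)-7-hydroxy-3,4-dihydro-2H-chromen-2-yl]-2,2-dimethyl-7-(3-methylbut-2-en-1-yl)-2H-chromen-8-ol | CC(C)=CCc1c([C@H]2CCc3ccc(O)cc3O2)cc2c(c1O)OC(C)(C)C=C2 | target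

Total step count: 17. Longest linear sequence: 15 steps (steps 3–17, from 4 to 25); steps 1–2 form the two-step side branch to 3.

Steps most likely to fail

Step 11. Both partners carry an ortho substituent. Attack at the hindered terminus may therefore slow down, the linear ether may gain ground, facial control may erode, and the electron-rich branched product may re-ionise on the catalyst. The fallback sets out from 11 and returns at 16, taking the stereocentre from a reagent-controlled ketone reduction and transferring it stereospecifically. Vinylmagnesium bromide adds to 11 to give racemic 1-ArB-prop-2-en-1-ol F1. MnO2 oxidises this to the aryl vinyl ketone 1-ArB-prop-2-en-1-one F2. Corey–Bakshi–Shibata reduction with the (S)-methyl oxazaborolidine and catecholborane, the aryl group acting as the large substituent, should give (R)-1-ArB-prop-2-en-1-ol F3. Methyl chloroformate and pyridine convert it into the branched (R)-1-ArB-prop-2-en-1-yl methyl carbonate F4. Rhodium-catalysed allylic etherification (RhCl(PPh3)3, P(OMe)3, THF) follows with sodium 5-(methoxymethoxy)-2-vinylphenoxide F5, made from 3 and NaN(SiMe3)2. This reaction type accepts ortho-substituted phenoxides. It substitutes at the more substituted terminus with net retention and gives 16.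

Step 12. The alkylidene may engage the prenyl olefin. The catalyst may rest as a chelated 2-alkoxybenzylidene. The 2H-chromene may open electrocyclically or oxidise during a slow reaction. The fallback sets out from 14 and returns at 18. It closes ring C at C4–C4a instead, so neither metathesis nor olefin reduction is needed. 4-Bromobenzene-1,3-diol F6 is protected at the hydroxyl remote from bromine (MOMCl, K2CO3) to give 2-bromo-5-(methoxymethoxy)phenol F7. n-BuLi converts this into lithium 2-bromo-5-(methoxymethoxy)phenoxide F8, which is coupled with 14 under the catalyst of step 11 to give (R)-1-ArB-prop-2-en-1-yl 2-bromo-5-(methoxymethoxy)phenyl ether F9. 9-BBN-H hydroborates only the terminal vinyl group and leaves the prenyl olefin, giving the primary B-alkyl-9-borabicyclononane F10. Intramolecular B-alkyl Suzuki–Miyaura coupling (PdCl2(dppf), K3PO4, THF/DMF/H2O, 60 °C, dilute) then gives flavan 18.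

Step 17. Protic acid may drive cyclisation of the prenyl group onto the freed C3' hydroxyl, addition to the ring D olefin, or ionisation of the para-alkoxybenzylic C2–O1 bond with loss of configuration. The fallback sets out from 24 and returns at 25. It replaces acetal hydrolysis by a protecting-group exchange under buffered aprotic conditions followed by fluoride. Triethylsilyl triflate and 2,2'-bipyridyl in CH2Cl2 at 0 °C convert aromatic MOM ethers directly into silyl ethers, giving the bis(triethylsilyl) ether of the target F11. Bu4NF buffered with acetic acid in THF at 0 °C then releases 25.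

Further compounds
F1 | step 11 | racemic 1-ArB-prop-2-en-1-ol | CC(C)=CCc1c(C(O)C=C)ccc(OCOCC[Si](C)(C)C)c1OCOC
F2 | step 11 | 1-ArB-prop-2-en-1-one | CC(C)=CCc1c(C(=O)C=C)ccc(OCOCC[Si](C)(C)C)c1OCOC
F3 | step 11 | (R)-1-ArB-prop-2-en-1-ol | CC(C)=CCc1c([C@@H](C=C)O)ccc(OCOCC[Si](C)(C)C)c1OCOC
F4 | step 11 | (R)-1-ArB-prop-2-en-1-yl methyl carbonate | CC(C)=CCc1c([C@@H](C=C)OC(=O)OC)ccc(OCOCC[Si](C)(C)C)c1OCOC
F5 | step 11 | sodium 5-(methoxymethoxy)-2-vinylphenoxide | C=Cc1ccc(OCOC)cc1[O-].[Na+]
F6 | step 12 | 4-bromobenzene-1,3-diol | Oc1ccc(Br)c(O)c1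
F7 | step 12 | 2-bromo-5-(methoxymethoxy)phenol | COCOc1ccc(Br)c(O)c1
F8 | step 12 | lithium 2-bromo-5-(methoxymethoxy)phenoxide | COCOc1ccc(Br)c([O-])c1.[Li+]
F9 | step 12 | (R)-1-ArB-prop-2-en-1-yl 2-bromo-5-(methoxymethoxy)phenyl ether | CC(C)=CCc1c([C@@H](C=C)Oc2cc(OCOC)ccc2Br)ccc(OCOCC[Si](C)(C)C)c1OCOC
F10 | step 12 | (R)-9-{3-ArB-3-[2-bromo-5-(methoxymethoxy)phenoxy]propyl}-9-borabicyclo[3.3.1]nonane | CC(C)=CCc1c([C@@H](CCB2C3CCCC2CCC3)Oc2cc(OCOC)ccc2Br)ccc(OCOCC[Si](C)(C)C)c1OCOC
F11 | step 17 | bis(triethylsilyl) ether of 25 (2R) | CC(C)=CCc1c([C@H]2CCc3ccc(O[Si](CC)(CC)CC)cc3O2)cc2c(c1O[Si](CC)(CC)CC)OC(C)(C)C=C2
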